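Remark on numbering: the germacrane locants of the target (C1 furanone carbonyl, C2, C3 enol-ether carbon, C4–C10 ring carbons, C11–C13 lactone carbons, C14 methyl on C10, C15 hydroxymethyl on C4) are used for the corresponding atoms of every intermediate.
Assumption: (1S,2S,4R)-limonene-1,2-diol, 2-bromomalonaldehyde and 2,2-dimethyl-1,3-dioxan-5-one are taken as commercial.

## Analysis of the target

Target 37 is a germacranolide whose ten-membered carbocycle (C1–C10) is bridged by an oxygen between C3 and C10. The bridge atoms C10, C1, C2, C3 and that oxygen form a 3(2H)-furanone, and the ring is trans-fused at C6–C7 to an α-methylene-γ-butyrolactone. There are six stereocentres: the isolated quaternary C10 (S) and the contiguous run C4 (R, tertiary alcohol with the C15 hydroxymethyl), C5 (S, acetate), C6 (S, lactone oxygen), C7 (R) and C8 (R, methacrylate). The C5 and C6 oxygens are anti in the zigzag of C4–C7. C7–H and C8–O are related as in a syn addition to a 7,8-(E)-alkene. The C4 oxygen lies anti to the C5–C6 bond when C4/C5 are read as a former alkene. The molecule holds two Michael acceptors, a vinylogous ester, and an acetate flanked by a free tertiary and a free primary hydroxyl, so the last steps must avoid base (acyl migration, conjugate addition). The difficulty is the ten-membered ring itself, which resists end-to-end closure, together with five contiguous stereocentres on a flexible ring. The strategy rests on the pattern around the ring: C3 at ketone level, vicinal oxygens on C5/C6, and H/OH across C7–C8. This is the array (ketone, new σ bond, alkene) left by an oxy-Cope rearrangement of a 1,2-dialkenylcyclohexanol in which C3 and C8 were bonded.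

## Retrosynthetic reasoning

37 from 36. Only the two silyl ethers on O4 and O15 are removed at the end, under acidic fluoride conditions. The base-sensitive ester array is thus released without base.

36 from 34 (C3–O bond of the bridge cut). The furanone is a cyclodehydration product of an α′-hydroxy-1,3-diketone, so it is traced to the C1 carbinol/C10 tertiary alcohol 34. No stereocentre is made, because C10 carries its oxygen from the start. The forward step needs O10 to be the only free nucleophile, which is why O4, O5 and O15 are blocked in 34.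

34 from 32 and 28 (O6–C12 and C11=C13 cut). The lactone is closed by acid from the acrylic acid 32 when the C6 ether and the C1/C10 acetonide fall together. The exocyclic methylene is put on at the aldehyde stage (31) through an iminium salt, because lactone enolate chemistry would not tolerate the acetate and methacrylate already present in 28.

28 from 25. The O5/O15 acetonide is exchanged for the final C5 acetate and a robust C15 silyl ether while the C1/C10 acetonide stays. This orders the two acetals by their hydrolysis rates.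

25 from 21 (C4–O, O8-acyl and C8–O/C7–H cut). The ketone 25 comes from Rubottom oxidation of the silyl enol ether, and the C8 ester from hydroboration of the C7=C8 alkene of 21 followed by acylation (22, 23). Both alkenes are exactly what the key step leaves. Hydroboration is placed first, while C3 is still masked as its enol ether.

21 from 18 (key disconnection: C5–C6 cut, C3–C8 re-formed). The ring is contracted to the cyclohexanol 18, in which C3 and C8 are bonded and both carry enol-ether alkenyl groups. The choice of diastereomer and alkene geometries follows from three points: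
- The C3=C4 enol ether of 21 is tetrasubstituted and trans in the ring, so neither substituent can pass through the ring and the exposed face of C4 is fixed by the rearrangement.
- The target needs the C4 oxygen anti to the new C5–C6 bond, hence O5 cis to C15 on the C4=C5 alkene (a 4H-1,3-dioxin). It needs C7–H anti to that bond, hence O6 cis to C8 (a Z enol ether).
- With these geometries the correct C5/C6 configuration requires the (3S,8S) ring centres, that is the C8 alkenyl group cis to the C10 oxygen. The trans-fused C1/C10 acetonide holds the chair with C14 axial, which makes this the thermodynamic arrangement.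

18 from 16 and 8 (C3–C4 cut). The carbinol comes from equatorial addition of the dioxinyl metal derived from 8 to ketone 16. The ring of 8 fixes the enol ether geometry and protects O5 and O15 at once.

16 from 14 and 5 (C7–C8 cut). The α-alkenyl ketone comes from palladium-catalysed coupling of the enol silane of 14 with alkenyl bromide 5. C8 is epimerisable and settles equatorial under the lock.

14 from 9, 5 from 1, 8 from 6. Ketone 14 is the degradation product of the chiral-pool diol 9, which supplies C10 with its oxygen and methyl group. Bromide 5 is built from 1, whose enol O-alkylation gives the required Z geometry. Stannane 8 is built from 6 through its enol triflate 7.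

## Alternatives that were turned down

Alternative 1: The disconnection is the C10–O bond of the bridge. In the forward step, acid lets the C3 carbonyl oxygen of a ten-membered 3-keto-1(10)-epoxide open the epoxide at the tertiary C10 with inversion, giving the bridged 1-hydroxy-2,3-dihydrofuran A1, one oxidation short of the furanone.
- For it: the step is biomimetic and stereospecific at C10, and A1 already carries both esters and the methylene lactone. In what remains after its key step it is stronger than the chosen route.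
- Against it: it presupposes the ten-membered ring with C4–C8 in place and an epoxide of defined face, and does not say how that ring is made. Acid on a medium-ring epoxide also invites transannular hydride shifts and ring contraction, and the C1 carbinol must then be oxidised beside an acid-labile acetonide.
- Comparison: the chosen route spends its key step on the ring and two stereocentres. It forms the same bridge later by cyclodehydration (step 25), where C10 is not at risk.

Alternative 2: The C4–C8 segment is traced to a furyl carbinol. Photooxygenation of the furan (C5–C8) and reduction of the endoperoxide let the C4 hydroxyl close on C8, giving the pyranone A2.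
- For it: the precursor is cheap, and the quaternary C4 is secured early with its oxygen and both carbon arms. On early, unambiguous control of C4 it is stronger than the chosen route, which sets C4 late through the face left open after ring expansion.
- Against it: A2 is only a five-carbon segment. Reduction at C5, oxygenation at C6, a carbon substituent at C7, chain extension at C8 and elaboration of the alkyne into C2/C3 all remain, and the ten-membered ring must still be closed end to end.
- Comparison: the chosen route is shorter to the ring and makes the ring, C5 and C6 in one step.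

Alternative 3: The disconnection is C4–C5. A one-electron reductant (divalent samarium) couples the C4 ketone and the C5 aldehyde of an open-chain precursor that already holds furanone and lactone, closing the ring as diol A3.
- For it: it is convergent and, like the chosen route, makes the ring and two stereocentres in one step. Fewer operations remain after the key step, so on post-key-step economy it is stronger.
- Against it: a ten-membered ring is closed end to end (entropy, transannular strain, high dilution). The C4 ketone is conjugated to the furanone and flanked by an α-alkoxy group, so electron transfer can reduce the vinylogous ester or expel the α-oxygen instead of giving the ketyl. The aldehyde is α-oxygenated and epimerisable, and facial control at both carbonyls in a floppy macrocyclic transition state cannot be predicted.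
- Comparison: the chosen route closes the ring by a sigmatropic shift without entropic penalty and with stereochemistry fixed by a chair. It pays with a longer sequence after the key step.

Key step: step 14

## Steps

Step 1
Reactants: 1 2-bromomalonaldehyde
Product: 2 (2Z)-2-bromo-3-(methoxymethoxy)prop-2-enal
Conditions: MeOCH2Cl, i-Pr2NEt, CH2Cl2, 0 °C
Reagents that add atoms: chloromethyl methyl ether, COCCl
Why: O-Alkylation of the acidic enol of a vinylogous formic acid; the alkoxy group settles trans to the formyl group and therefore cis to bromine, the Z geometry later needed for O6 cis to C8.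

Step 2
Reactants: 2 (2Z)-2-bromo-3-(methoxymethoxy)prop-2-enal
Product: 3 (1Z)-2-bromo-1-(methoxymethoxy)buta-1,3-diene
Conditions: Ph3PCH3Br, KN(SiMe3)2, THF, −78 → 0 °C
Reagents that add atoms: methyltriphenylphosphonium bromide, C[P+](c1ccccc1)(c1ccccc1)c1ccccc1.[Br-]
Why: Wittig methylenation of the aldehyde; the non-stabilised ylide attacks the formyl group and leaves the enol ether geometry untouched.

Step 3
Reactants: 3 (1Z)-2-bromo-1-(methoxymethoxy)buta-1,3-diene
Product: 4 (3Z)-3-bromo-4-(methoxymethoxy)but-3-en-1-ol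
Conditions: 9-BBN, THF, 0 → 25 °C; then NaOH, H2O2, 0 °C
Reagents that add atoms: hydrogen peroxide, OO
Why: Hydroboration–oxidation; the hindered borane adds only to the terminal vinyl group with boron on the end carbon, the trisubstituted bromo enol ether being inert.

Step 4
Reactants: 4 (3Z)-3-bromo-4-(methoxymethoxy)but-3-en-1-ol
Product: 5 1-({[(3Z)-3-bromo-4-(methoxymethoxy)but-3-en-1-yl]oxy}methyl)-4-methoxybenzene
Conditions: NaH, 4-MeOC6H4CH2Cl, n-Bu4NI (cat.), THF, 0 °C
Reagents that add atoms: 4-methoxybenzyl chloride, COc1ccc(CCl)cc1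
Why: Williamson etherification; at 0 °C the primary alkoxide is too weak a base to dehydrobrominate the alkenyl bromide.

Step 5
Reactants: 6 2,2-dimethyl-1,3-dioxan-5-one
Product: 7 2,2-dimethyl-4H-1,3-dioxin-5-yl trifluoromethanesulfonate
Conditions: KN(SiMe3)2, THF, −78 °C; then PhNTf2, −78 → 0 °C
Reagents that add atoms: N-phenylbis(trifluoromethanesulfonimide), O=S(=O)(N(c1ccccc1)S(=O)(=O)C(F)(F)F)C(F)(F)F
Why: Enol triflate formation from the kinetic enolate; the six-membered ring forces O5 and C15 onto the same side of the new double bond.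

Step 6
Reactants: 7 2,2-dimethyl-4H-1,3-dioxin-5-yl trifluoromethanesulfonate
Product: 8 trimethyl(2,2-dimethyl-4H-1,3-dioxin-5-yl)stannane
Conditions: Me3SnSnMe3, Pd(PPh3)4 (cat.), LiCl, THF, 65 °C
Reagents that add atoms: hexamethylditin, C[Sn](C)(C)[Sn](C)(C)C
Why: Palladium-catalysed stannylation of an alkenyl triflate with a distannane (Stille-type); it gives a reagent that can be lithiated at −78 °C without opening the ring.

Step 7
Reactants: 9 (1S,2S,4R)-limonene-1,2-diol [(1S,2S,4R)-1-methyl-4-(prop-1-en-2-yl)cyclohexane-1,2-diol]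
Product: 10 1-[(1R,3S,4S)-3,4-dihydroxy-4-methylcyclohexyl]ethan-1-one
Conditions: O3, CH2Cl2/MeOH, −78 °C; then Me2S, −78 → 25 °C
Reagents that add atoms: ozone, [O-][O+]=O
Why: Ozonolysis of the 1,1-disubstituted alkene with reductive work-up gives the methyl ketone; the diol and its two stereocentres (later C1 and C10) are untouched.

Step 8
Reactants: 10 1-[(1R,3S,4S)-3,4-dihydroxy-4-methylcyclohexyl]ethan-1-one
Product: 11 (1R,3S,4S)-3,4-dihydroxy-4-methylcyclohexyl acetate
Conditions: mCPBA, NaHCO3, CH2Cl2, 25 °C
Reagents that add atoms: 3-chloroperbenzoic acid, O=C(OO)c1cccc(Cl)c1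
Why: Baeyer–Villiger oxidation; the secondary ring carbon migrates in preference to methyl and with retention, placing oxygen on the future C3.

Step 9
Reactants: 11 (1R,3S,4S)-3,4-dihydroxy-4-methylcyclohexyl acetate
Product: 12 (3aS,5R,7aS)-2,2,7a-trimethylhexahydro-1,3-benzodioxol-5-yl acetate (trans-fused acetonide)
Conditions: 2-methoxypropene, PPTS (cat.), CH2Cl2, 0 → 25 °C
Reagents that add atoms: 2-methoxypropene, COC(C)=C
Why: Kinetic acetonide formation on the trans-1,2-diol; closing the trans-fused dioxolane forces both oxygens equatorial and C14 axial, which is the conformational lock used in steps 12 to 14.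

Step 10
Reactants: 12 (3aS,5R,7aS)-2,2,7a-trimethylhexahydro-1,3-benzodioxol-5-yl acetate
Product: 13 (3aS,5R,7aS)-2,2,7a-trimethylhexahydro-1,3-benzodioxol-5-ol
Conditions: K2CO3 (cat.), MeOH, 25 °C
Reagents that add atoms: none
Why: Transesterification of the acetate to methanol; the acetonide is stable to base.

Step 11
Reactants: 13 (3aS,5R,7aS)-2,2,7a-trimethylhexahydro-1,3-benzodioxol-5-ol
Product: 14 (3aS,7aS)-2,2,7a-trimethyltetrahydro-1,3-benzodioxol-5(4H)-one
Conditions: Dess–Martin periodinane, NaHCO3, CH2Cl2, 25 °C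
Reagents that add atoms: none
Why: Dess–Martin oxidation of the secondary alcohol under buffered neutral conditions that spare the strained acetonide.

Step 12
Reactants: 14 (3aS,7aS)-2,2,7a-trimethyltetrahydro-1,3-benzodioxol-5(4H)-one; 5 1-({[(3Z)-3-bromo-4-(methoxymethoxy)but-3-en-1-yl]oxy}methyl)-4-methoxybenzene
Product: 16 (3aS,6S,7aS)-6-[(1Z)-1-(methoxymethoxy)-4-[(4-methoxybenzyl)oxy]but-1-en-2-yl]-2,2,7a-trimethyltetrahydro-1,3-benzodioxol-5(4H)-one (α-alkenyl ketone; C8 substituent equatorial), via trimethylsilyl enol ether 15 (not isolated)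
Conditions: LiN(SiMe3)2, Me3SiCl, THF, −78 °C; then 5, Pd2(dba)3 (cat.), P(t-Bu)3 (cat.), Bu3SnF, PhMe, 80 °C; then DBU (cat.), CH2Cl2, 25 °C
Reagents that add atoms: none
Why: Kinetic enol silylation on the side away from the oxygenated ring-fusion carbon, then coupling of the silyl enol ether with the alkenyl bromide under zerovalent palladium catalysis through a tin enolate, a known α-alkenylation that needs no strong base and so spares the bromide. The new C8 centre settles thermodynamically (DBU) with the alkenyl group equatorial and cis to the C10 oxygen, because the axial position is syn to the axial C14 methyl of the locked chair.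

Step 13
Reactants: 16 (3aS,6S,7aS)-6-[(1Z)-1-(methoxymethoxy)-4-[(4-methoxybenzyl)oxy]but-1-en-2-yl]-2,2,7a-trimethyltetrahydro-1,3-benzodioxol-5(4H)-one; 8 trimethyl(2,2-dimethyl-4H-1,3-dioxin-5-yl)stannane
Product: 18 (3aS,5S,6S,7aS)-5-(2,2-dimethyl-4H-1,3-dioxin-5-yl)-6-[(1Z)-1-(methoxymethoxy)-4-[(4-methoxybenzyl)oxy]but-1-en-2-yl]-2,2,7a-trimethylhexahydro-1,3-benzodioxol-5-ol (trans-1,2-dialkenyl cyclohexanol), via 5-lithio-2,2-dimethyl-4H-1,3-dioxin 17 (not isolated)
Conditions: 8, MeLi, THF, −78 °C; CeCl3, −78 °C; then 16, −78 → −40 °C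
Reagents that add atoms: none
Why: Tin–lithium exchange and 1,2-addition of the organocerium reagent, whose low basicity suppresses enolisation of the acidic C8–H. The bulky alkenyl nucleophile attacks the locked chair equatorially, so C3 is formed with axial OH and the two alkenyl groups trans-diequatorial.

Step 14
Reactants: 18 (3aS,5S,6S,7aS)-5-(2,2-dimethyl-4H-1,3-dioxin-5-yl)-6-[(1Z)-1-(methoxymethoxy)-4-[(4-methoxybenzyl)oxy]but-1-en-2-yl]-2,2,7a-trimethylhexahydro-1,3-benzodioxol-5-ol
Product: 21 (1S,5R,6S,10S)-3-(tert-butyldimethylsilyloxy)-1,10:5,15-bis(isopropylidenedioxy)-6-(methoxymethoxy)-12-(4-methoxybenzyloxy)-13-norgermacra-3,7-diene (7E; C2 trans to C5 on C3=C4), via potassium alkoxide 19 (not isolated), via potassium enolate 20 (not isolated)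
Conditions: KH, 18-crown-6, THF, 0 → 25 °C; then t-BuMe2SiCl, −78 → 0 °C
Reagents that add atoms: tert-butyldimethylsilyl chloride, CC(C)(C)[Si](C)(C)Cl
Why: The potassium alkoxide 19 undergoes an anionic oxy-Cope [3,3]-sigmatropic shift through a chair: C3–C8 breaks as C5–C6 forms, and the six-membered ring grows by four atoms into the ten-membered enolate 20, which is silylated on oxygen. The closest known reaction type is the anionic oxy-Cope ring expansion of trans-1,2-dialkenylcyclohexanols to cyclodec-5-enones. The ten-membered ring is closed by ring expansion, not by end-to-end cyclisation, so no dilution is needed. The trans-fused acetonide holds both alkenyl groups equatorial, which is the chair with both ring bonds equatorial and gives two trans ring double bonds. At C5 the oxygen is trans to C3 within the dioxin ring and sits equatorial; at C6 the oxygen is cis to C8 and sits axial. With the chair sense fixed by the (3S,8S) ring centres this gives the anti C5/C6 diol in the configuration of the target. The step needs chair over boat and [3,3] shift over fragmentation or loss of the β-oxygen from the enolate; pre-organisation by the lock and cold silylation serve this. The same chair leaves on the outside of the new ring exactly the faces of C4 and of C7=C8 that steps 15 and 17 must attack.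

Step 15
Reactants: 21 (1S,5R,6S,10S)-3-(tert-butyldimethylsilyloxy)-1,10:5,15-bis(isopropylidenedioxy)-6-(methoxymethoxy)-12-(4-methoxybenzyloxy)-13-norgermacra-3,7-diene
Product: 22 (1S,5R,6S,7R,8R,10S)-3-(tert-butyldimethylsilyloxy)-1,10:5,15-bis(isopropylidenedioxy)-6-(methoxymethoxy)-12-(4-methoxybenzyloxy)-13-norgermacr-3-en-8-ol
Conditions: BH3·THF, THF, −20 → 0 °C; then NaBO3·4H2O, THF/H2O, 25 °C
Reagents that add atoms: sodium perborate, [Na+].[Na+].O[B-]1(O)OO[B-](O)(O)OO1
Why: Hydroboration–oxidation; boron goes to C8, the less substituted carbon and the one remote from the allylic C6 oxygen. Syn addition to the outer face of the trans alkene in the crossed conformation inherited from the chair sets C7 (R) and C8 (R); the tetrasubstituted silyl enol ether reacts more slowly and survives the mild oxidant.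

Step 16
Reactants: 22 (1S,5R,6S,7R,8R,10S)-3-(tert-butyldimethylsilyloxy)-1,10:5,15-bis(isopropylidenedioxy)-6-(methoxymethoxy)-12-(4-methoxybenzyloxy)-13-norgermacr-3-en-8-ol
Product: 23 the 8-O-(2-methylprop-2-enoyl) ester of 22 (C8 methacrylate)
Conditions: methacrylic anhydride, Et3N, DMAP (cat.), CH2Cl2, 0 → 25 °C
Reagents that add atoms: methacrylic anhydride, CC(=C)C(=O)OC(=O)C(C)=C
Why: DMAP-catalysed acylation installs the final C8 ester early; every later step is acidic, oxidative or only weakly basic, so it serves as its own protecting group.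

Step 17
Reactants: 23 the C8 methacrylate of 22
Product: 25 (1S,4R,5S,6S,7R,8R,10S)-4-(tert-butyldimethylsilyloxy)-1,10:5,15-bis(isopropylidenedioxy)-6-(methoxymethoxy)-12-(4-methoxybenzyloxy)-3-oxo-13-norgermacran-8-yl methacrylate, via 3,4-epoxy silyl ether 24 (not isolated)
Conditions: mCPBA, NaHCO3, CH2Cl2, −20 → 25 °C
Reagents that add atoms: 3-chloroperbenzoic acid, O=C(OO)c1cccc(Cl)c1
Why: Rubottom oxidation; the peracid epoxidises the electron-rich enol ether on its only accessible face, which cannot change because no substituent of this tetrasubstituted trans-cycloalkene can pass through the ring. Silyl migration from O3 to the new oxygen gives the C3 ketone with C4 (R) already protected as its silyl ether.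

Step 18
Reactants: 25 (1S,4R,5S,6S,7R,8R,10S)-4-(tert-butyldimethylsilyloxy)-1,10:5,15-bis(isopropylidenedioxy)-6-(methoxymethoxy)-12-(4-methoxybenzyloxy)-3-oxo-13-norgermacran-8-yl methacrylate
Product: 26 the 5,15-diol of 25 (C1/C10 acetonide retained)
Conditions: AcOH/THF/H2O (3:1:1), 25 °C
Reagents that add atoms: none
Why: Selective acetal hydrolysis; the six-membered 1,3-dioxane acetonide on O5/O15 should cleave faster than the dioxolane on the hindered C1/C10 pair, and the MOM, PMB and tertiary silyl ethers are stable.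

Step 19
Reactants: 26 the 5,15-diol of 25
Product: 28 (1S,4R,5S,6S,7R,8R,10S)-5-acetoxy-4-(tert-butyldimethylsilyloxy)-15-(tert-butyldiphenylsilyloxy)-1,10-(isopropylidenedioxy)-6-(methoxymethoxy)-12-(4-methoxybenzyloxy)-3-oxo-13-norgermacran-8-yl methacrylate, via 15-O-silyl ether 27 (not isolated)
Conditions: t-BuPh2SiCl, imidazole, DMAP (cat.), CH2Cl2, 0 → 25 °C; then Ac2O, Et3N, 25 → 40 °C
Reagents that add atoms: tert-butyldiphenylsilyl chloride, CC(C)(C)[Si](Cl)(c1ccccc1)c1ccccc1; acetic anhydride, CC(=O)OC(C)=O
Why: Selective silylation of the primary hydroxyl, then acetylation of the one remaining secondary hydroxyl in the same flask; the C5 acetate of the target is thereby in place with no free neighbouring hydroxyl.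

Step 20
Reactants: 28 the 5-acetate 15-silyl ether
Product: 29 the 12-alcohol of 28 (PMB ether removed)
Conditions: DDQ, CH2Cl2/pH 7 buffer, 0 °C
Reagents that add atoms: none
Why: Oxidative cleavage of the 4-methoxybenzyl ether by DDQ under buffered conditions; silyl ethers, esters, the MOM ether and the acetonide are unaffected.

Step 21
Reactants: 29 the 12-alcohol
Product: 30 the 12-aldehyde (C11H2–C12HO)
Conditions: Dess–Martin periodinane, NaHCO3, CH2Cl2, 25 °C
Reagents that add atoms: none
Why: Dess–Martin oxidation of the only free hydroxyl to the aldehyde without epimerisation at C7.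

Step 22
Reactants: 30 the 12-aldehyde
Product: 31 the 11(13)-en-12-al (α-methylene aldehyde)
Conditions: CH2=NMe2+ I−, Et3N, CH2Cl2, 25 °C
Reagents that add atoms: N,N-dimethylmethyleneiminium iodide, C=[N+](C)C.[I-]
Why: α-Methylenation of the aldehyde by Mannich addition to the iminium salt and loss of dimethylamine; this introduces C13 without the strong base that the acetate and methacrylate would not tolerate.

Step 23
Reactants: 31 the 11(13)-en-12-al
Product: 32 the 11(13)-en-12-oic acid (2-substituted acrylic acid)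
Conditions: NaClO2, NaH2PO4, 2-methyl-2-butene, t-BuOH/H2O, 0 → 25 °C
Reagents that add atoms: sodium chlorite, [Na+].[O-]Cl=O
Why: Pinnick oxidation of the enal to the acid; the alkene scavenger protects the other double bonds from hypochlorite.

Step 24
Reactants: 32 the 11(13)-en-12-oic acid
Product: 34 (1S,4R,5S,6S,7R,8R,10S)-5-acetoxy-4-(tert-butyldimethylsilyloxy)-15-(tert-butyldiphenylsilyloxy)-1,10-dihydroxy-8-(methacryloyloxy)-3-oxogermacr-11(13)-en-12,6-olide, via seco acid triol 33 (not isolated)
Conditions: CF3CO2H/CH2Cl2/H2O (10:10:1), 0 → 25 °C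
Reagents that add atoms: none
Why: Acidolysis of the MOM ether and of the remaining acetonide; the freed C6 hydroxyl, the only one within reach since O8 is esterified, lactonises onto the acrylic acid to the γ-lactone. The trans ring fusion is already fixed by C6 and C7.

Step 25
Reactants: 34 the 1,10-diol lactone
Product: 36 4-O-(tert-butyldimethylsilyl)-15-O-(tert-butyldiphenylsilyl) ether of 37, via 10-hydroxy-1,3-diketone 35 (not isolated)
Conditions: Dess–Martin periodinane, NaHCO3, CH2Cl2, 25 °C; then p-TsOH·H2O (cat.), CH2Cl2, 25 °C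
Reagents that add atoms: none
Why: Oxidation of the single secondary alcohol gives the α′-hydroxy-1,3-diketone; its C10 hydroxyl adds to the C3 carbonyl (five-membered ring, exo attack) and acid-catalysed dehydration gives the 3(2H)-furanone. With O4, O5 and O15 blocked this is the only cyclisation open.

Step 26
Reactants: 36 the bis-silyl ether of 37
Product: 37 (4R,5S,6S,7R,8R,10S)-5-acetoxy-4,15-dihydroxy-8-(2-methylprop-2-enoyloxy)-1-oxo-3,10-epoxygermacra-2,11(13)-dien-12,6-olide (target)
Conditions: HF·pyridine, pyridine, THF, 0 → 25 °C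
Reagents that add atoms: none
Why: Fluoride-mediated desilylation under mildly acidic conditions removes both silyl ethers without acyl migration and without harming the two Michael acceptors.

## Compound list

1 | 2-bromomalonaldehyde | O=CC(Br)C=O | starting material
2 | (2Z)-2-bromo-3-(methoxymethoxy)prop-2-enal | COCO/C=C(Br)/C=O | intermediate
3 | (1Z)-2-bromo-1-(methoxymethoxy)buta-1,3-diene | COCO/C=C(Br)/C=C | intermediate
4 | (3Z)-3-bromo-4-(methoxymethoxy)but-3-en-1-ol | COCO/C=C(Br)/CCO | intermediate
5 | 1-({[(3Z)-3-bromo-4-(methoxymethoxy)but-3-en-1-yl]oxy}methyl)-4-methoxybenzene | COCO/C=C(Br)/CCOCc1ccc(OC)cc1 | intermediate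
6 | 2,2-dimethyl-1,3-dioxan-5-one | CC1(C)OCC(=O)CO1 | starting material
7 | 2,2-dimethyl-4H-1,3-dioxin-5-yl trifluoromethanesulfonate | CC1(C)OCC(OS(=O)(=O)C(F)(F)F)=CO1 | intermediate
8 | trimethyl(2,2-dimethyl-4H-1,3-dioxin-5-yl)stannane | CC1(C)OCC([Sn](C)(C)C)=CO1 | intermediate
9 | (1S,2S,4R)-limonene-1,2-diol | CC(=C)[C@@H]1CC[C@](C)(O)[C@@H](O)C1 | starting material
10 | 1-[(1R,3S,4S)-3,4-dihydroxy-4-methylcyclohexyl]ethan-1-one | CC(=O)[C@@H]1CC[C@](C)(O)[C@@H](O)C1 | intermediate
11 | (1R,3S,4S)-3,4-dihydroxy-4-methylcyclohexyl acetate | CC(=O)O[C@@H]1CC[C@](C)(O)[C@@H](O)C1 | intermediate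
12 | (3aS,5R,7aS)-2,2,7a-trimethylhexahydro-1,3-benzodioxol-5-yl acetate | CC(=O)O[C@@H]1CC[C@]2(C)OC(C)(C)O[C@H]2C1 | intermediate
13 | (3aS,5R,7aS)-2,2,7a-trimethylhexahydro-1,3-benzodioxol-5-ol | O[C@@H]1CC[C@]2(C)OC(C)(C)O[C@H]2C1 | intermediate
14 | (3aS,7aS)-2,2,7a-trimethyltetrahydro-1,3-benzodioxol-5(4H)-one | O=C1CC[C@]2(C)OC(C)(C)O[C@H]2C1 | intermediate
15 | trimethyl{[(3aS,7aS)-2,2,7a-trimethyl-3a,4,7,7a-tetrahydro-1,3-benzodioxol-5-yl]oxy}silane (formed in the flask) | C[Si](C)(C)OC1=CC[C@]2(C)OC(C)(C)O[C@H]2C1 | intermediate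
16 | (3aS,6S,7aS)-6-[(1Z)-1-(methoxymethoxy)-4-[(4-methoxybenzyl)oxy]but-1-en-2-yl]-2,2,7a-trimethyltetrahydro-1,3-benzodioxol-5(4H)-one | O=C1[C@H](/C(CCOCc3ccc(OC)cc3)=C\OCOC)C[C@]2(C)OC(C)(C)O[C@H]2C1 | intermediate
17 | 5-lithio-2,2-dimethyl-4H-1,3-dioxin (formed in the flask) | [Li]C1=COC(C)(C)OC1 | intermediate
18 | (3aS,5S,6S,7aS)-5-(2,2-dimethyl-4H-1,3-dioxin-5-yl)-6-[(1Z)-1-(methoxymethoxy)-4-[(4-methoxybenzyl)oxy]but-1-en-2-yl]-2,2,7a-trimethylhexahydro-1,3-benzodioxol-5-ol | O[C@]1(C2=COC(C)(C)OC2)[C@H](/C(CCOCc4ccc(OC)cc4)=C\OCOC)C[C@]3(C)OC(C)(C)O[C@H]3C1 | intermediate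
19 | potassium alkoxide of 18 (formed in the flask) | [K+].[O-][C@]1(C2=COC(C)(C)OC2)[C@H](/C(CCOCc4ccc(OC)cc4)=C\OCOC)C[C@]3(C)OC(C)(C)O[C@H]3C1 | intermediate
20 | ten-membered potassium enolate, C3 oxido analogue of 21 (formed in the flask) | [K+].C1/C([O-])=C(COC(C)(C)O2)/[C@@H]2[C@@H](OCOC)/C(CCOCc4ccc(OC)cc4)=C/C[C@]3(C)OC(C)(C)O[C@H]31 | intermediate
21 | (1S,5R,6S,10S)-3-(tert-butyldimethylsilyloxy)-1,10:5,15-bis(isopropylidenedioxy)-6-(methoxymethoxy)-12-(4-methoxybenzyloxy)-13-norgermacra-3,7-diene (7E; C2 trans to C5 on C3=C4) | C1/C(O[Si](C)(C)C(C)(C)C)=C(COC(C)(C)O2)/[C@@H]2[C@@H](OCOC)/C(CCOCc4ccc(OC)cc4)=C/C[C@]3(C)OC(C)(C)O[C@H]31 | intermediate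
22 | (1S,5R,6S,7R,8R,10S)-8-hydroxy derivative of 21 with C7–H (13-norgermacr-3-en-8-ol) | C1/C(O[Si](C)(C)C(C)(C)C)=C(COC(C)(C)O2)/[C@@H]2[C@@H](OCOC)[C@H](CCOCc4ccc(OC)cc4)[C@H](O)C[C@]3(C)OC(C)(C)O[C@H]31 | intermediate
23 | C8 methacrylate of 22 | C1/C(O[Si](C)(C)C(C)(C)C)=C(COC(C)(C)O2)/[C@@H]2[C@@H](OCOC)[C@H](CCOCc4ccc(OC)cc4)[C@H](OC(=O)C(C)=C)C[C@]3(C)OC(C)(C)O[C@H]31 | intermediate
24 | 3,4-epoxide of 23 with the silyloxy group on C3 (formed in the flask) | C1[C@@]2(O[Si](C)(C)C(C)(C)C)O[C@]2(COC(C)(C)O3)[C@@H]3[C@@H](OCOC)[C@H](CCOCc5ccc(OC)cc5)[C@H](OC(=O)C(C)=C)C[C@]4(C)OC(C)(C)O[C@H]41 | intermediate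
25 | (1S,4R,5S,6S,7R,8R,10S)-4-(tert-butyldimethylsilyloxy)-1,10:5,15-bis(isopropylidenedioxy)-6-(methoxymethoxy)-12-(4-methoxybenzyloxy)-3-oxo-13-norgermacran-8-yl methacrylate | C1C(=O)[C@@]2(O[Si](C)(C)C(C)(C)C)COC(C)(C)O[C@H]2[C@@H](OCOC)[C@H](CCOCc4ccc(OC)cc4)[C@H](OC(=O)C(C)=C)C[C@]3(C)OC(C)(C)O[C@H]31 | intermediate
26 | 5,15-diol of 25 (C1/C10 acetonide retained) | C1C(=O)[C@@](O[Si](C)(C)C(C)(C)C)(CO)[C@@H](O)[C@@H](OCOC)[C@H](CCOCc4ccc(OC)cc4)[C@H](OC(=O)C(C)=C)C[C@]3(C)OC(C)(C)O[C@H]31 | intermediate
27 | 15-O-(tert-butyldiphenylsilyl) ether of 26 (formed in the flask) | C1C(=O)[C@@](O[Si](C)(C)C(C)(C)C)(CO[Si](c5ccccc5)(c6ccccc6)C(C)(C)C)[C@@H](O)[C@@H](OCOC)[C@H](CCOCc4ccc(OC)cc4)[C@H](OC(=O)C(C)=C)C[C@]3(C)OC(C)(C)O[C@H]31 | intermediate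
28 | 5-O-acetyl derivative of 27 | C1C(=O)[C@@](O[Si](C)(C)C(C)(C)C)(CO[Si](c5ccccc5)(c6ccccc6)C(C)(C)C)[C@@H](OC(C)=O)[C@@H](OCOC)[C@H](CCOCc4ccc(OC)cc4)[C@H](OC(=O)C(C)=C)C[C@]3(C)OC(C)(C)O[C@H]31 | intermediate
29 | 12-alcohol from 28 | C1C(=O)[C@@](O[Si](C)(C)C(C)(C)C)(CO[Si](c5ccccc5)(c6ccccc6)C(C)(C)C)[C@@H](OC(C)=O)[C@@H](OCOC)[C@H](CCO)[C@H](OC(=O)C(C)=C)C[C@]3(C)OC(C)(C)O[C@H]31 | intermediate
30 | 12-aldehyde | C1C(=O)[C@@](O[Si](C)(C)C(C)(C)C)(CO[Si](c5ccccc5)(c6ccccc6)C(C)(C)C)[C@@H](OC(C)=O)[C@@H](OCOC)[C@H](CC=O)[C@H](OC(=O)C(C)=C)C[C@]3(C)OC(C)(C)O[C@H]31 | intermediate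
31 | 11(13)-en-12-al | C1C(=O)[C@@](O[Si](C)(C)C(C)(C)C)(CO[Si](c5ccccc5)(c6ccccc6)C(C)(C)C)[C@@H](OC(C)=O)[C@@H](OCOC)[C@H](C(=C)C=O)[C@H](OC(=O)C(C)=C)C[C@]3(C)OC(C)(C)O[C@H]31 | intermediate
32 | 11(13)-en-12-oic acid | C1C(=O)[C@@](O[Si](C)(C)C(C)(C)C)(CO[Si](c5ccccc5)(c6ccccc6)C(C)(C)C)[C@@H](OC(C)=O)[C@@H](OCOC)[C@H](C(=C)C(=O)O)[C@H](OC(=O)C(C)=C)C[C@]3(C)OC(C)(C)O[C@H]31 | intermediate
33 | 1,6,10-triol seco acid (formed in the flask) | C1C(=O)[C@@](O[Si](C)(C)C(C)(C)C)(CO[Si](c5ccccc5)(c6ccccc6)C(C)(C)C)[C@@H](OC(C)=O)[C@@H](O)[C@H](C(=C)C(=O)O)[C@H](OC(=O)C(C)=C)C[C@](C)(O)[C@H]1O | intermediate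
34 | (1S,4R,5S,6S,7R,8R,10S)-5-acetoxy-4-(tert-butyldimethylsilyloxy)-15-(tert-butyldiphenylsilyloxy)-1,10-dihydroxy-8-(methacryloyloxy)-3-oxogermacr-11(13)-en-12,6-olide | C1C(=O)[C@@](O[Si](C)(C)C(C)(C)C)(CO[Si](c5ccccc5)(c6ccccc6)C(C)(C)C)[C@@H](OC(C)=O)[C@H]2OC(=O)C(=C)[C@@H]2[C@H](OC(=O)C(C)=C)C[C@](C)(O)[C@H]1O | intermediate
35 | 10-hydroxy-1,3-dioxo analogue of 34 (formed in the flask) | C1C(=O)[C@@](O[Si](C)(C)C(C)(C)C)(CO[Si](c5ccccc5)(c6ccccc6)C(C)(C)C)[C@@H](OC(C)=O)[C@H]2OC(=O)C(=C)[C@@H]2[C@H](OC(=O)C(C)=C)C[C@](C)(O)C1=O | intermediate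
36 | 4-O-(tert-butyldimethylsilyl)-15-O-(tert-butyldiphenylsilyl) ether of 37 | C=C(C)C(=O)O[C@@H]1C[C@]2(C)OC(=CC2=O)[C@@](O[Si](C)(C)C(C)(C)C)(CO[Si](c3ccccc3)(c4ccccc4)C(C)(C)C)[C@@H](OC(C)=O)[C@H]2OC(=O)C(=C)[C@@H]21 | intermediate
37 | (4R,5S,6S,7R,8R,10S)-5-acetoxy-4,15-dihydroxy-8-(2-methylprop-2-enoyloxy)-1-oxo-3,10-epoxygermacra-2,11(13)-dien-12,6-olide | C=C(C)C(=O)O[C@@H]1C[C@]2(C)OC(=CC2=O)[C@@](O)(CO)[C@@H](OC(C)=O)[C@H]2OC(=O)C(=C)[C@@H]21 | target

## Step count and least certain steps

Total step count: 26. Longest linear sequence: 20 steps (steps 7 to 26, from 9). The side branches are steps 1 to 4 (bromide 5) and steps 5 and 6 (stannane 8).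

Step 14 (key step). The ring-expanded potassium enolate carries oxygen on C5 and C15, both β to the carbonyl carbon. It may expel one of them before it is silylated. The alkoxide may also revert by retro-addition, and the axial oxygen at C6 may slow the chair pathway enough for these processes to compete. Fallback: set out from 18, silylate the tertiary hydroxyl (t-BuMe2SiOTf, 2,6-lutidine, −78 → 0 °C) to the tert-butyldimethylsilyl ether of 18 F1, and heat it in base-washed glass (PhMe, about 200 °C, sealed tube). The neutral siloxy-Cope rearrangement runs through the same chair, never passes through a free enolate, and delivers the silyl enol ether directly, coming back to the route at 21.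

Step 12. Enolisation may not be regioselective between C8 and C2, and oxidative addition and transmetalation with the hindered, electron-rich bromide may be slow enough for protodesilylation to win. Fallback: set out from 14 through its enol silane 15. Saegusa oxidation (Pd(OAc)2, MeCN) gives the enone (3aS,7aS)-2,2,7a-trimethyl-3a,4-dihydro-1,3-benzodioxol-5(7aH)-one F2, which is easily separated from any regioisomer. α-Iodination (I2, pyridine) gives the iodoenone F3. Bromide 5 is converted with Me3SnSnMe3 and Pd(PPh3)4 into the alkenylstannane F4, and Stille coupling with F3 (Pd2(dba)3, AsPh3, CuI, DMF) gives the cross-conjugated dienone F5. Conjugate reduction with [(Ph3P)CuH]6 followed by DBU equilibration comes back to the route at 16.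

Step 15. The C7=C8 unit can turn through the ring by passing its hydrogen inside, so attack on the rotamer that shows the opposite face, or competing hydroboration of the enol ether, would erode the C7/C8 configuration. Fallback for attack on the opposite face: set out from 21 and carry out the Rubottom oxidation first (one equivalent of mCPBA, −40 °C), giving the C3 ketone C4 silyl ether with the 7,8-alkene intact F6. Epoxidise the alkene (mCPBA, 0 °C) to the 7,8-epoxide F7, formed on the same exposed face. Meinwald rearrangement (BF3·OEt2, −78 °C) moves hydride from C8 to C7 anti to the departing oxygen, which puts C7–H on the wanted face and gives the 3,8-diketone F8. The less hindered C8 ketone is reduced (NaBH4, MeOH, −78 °C) to the 8-hydroxy-3-ketone F9. Should the C8 epimer form, Mitsunobu esterification with methacrylic acid inverts it. Acylation with methacrylic anhydride comes back to the route at 25.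

Step 18. The two acetonides may not differ enough in rate, so that both are lost or the reaction stalls. Fallback: set out from 25 and hydrolyse both acetonides (AcOH/H2O, 50 °C) to the 1,5,10,15-tetraol F10. Silylate the primary hydroxyl (t-BuPh2SiCl, imidazole) to the 15-O-silyl 1,5,10-triol F11. An acetonide (2-methoxypropene, PPTS) can then engage only the C1/C10 diol, since O5 has no free partner, which gives 27. Acetylation comes back to the route at 28.

Step 24. Cleavage of the MOM ether may be slow under protic conditions mild enough to keep the silyl ethers, and long exposure risks loss of the tertiary silyl ether or acetyl migration from O5 to the freed O6. Fallback: set out from 31 and treat with Me2BBr (CH2Cl2, −78 °C, then aqueous NaHCO3). This cleaves the MOM ether and the acetonide under aprotic Lewis-acidic conditions, and the freed C6 hydroxyl closes on the C12 aldehyde to the 12,6-lactol 1,10-diol F12. Oxidation of the allylic lactol with MnO2 (CH2Cl2) gives the lactone directly, omitting step 23 and coming back to the route at 34.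

## Further compounds

F1 | step 14 | tert-butyldimethylsilyl ether of 18 at the C3 oxygen | CC(C)(C)[Si](C)(C)O[C@]1(C2=COC(C)(C)OC2)[C@H](/C(CCOCc4ccc(OC)cc4)=C\OCOC)C[C@]3(C)OC(C)(C)O[C@H]3C1
F2 | step 12 | (3aS,7aS)-2,2,7a-trimethyl-3a,4-dihydro-1,3-benzodioxol-5(7aH)-one | O=C1C=C[C@]2(C)OC(C)(C)O[C@H]2C1
F3 | step 12 | (3aS,7aS)-6-iodo-2,2,7a-trimethyl-3a,4-dihydro-1,3-benzodioxol-5(7aH)-one | O=C1C(I)=C[C@]2(C)OC(C)(C)O[C@H]2C1
F4 | step 12 | trimethyl[(1Z)-1-(methoxymethoxy)-4-[(4-methoxybenzyl)oxy]but-1-en-2-yl]stannane | COCO/C=C([Sn](C)(C)C)/CCOCc1ccc(OC)cc1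
F5 | step 12 | (3aS,7aS)-6-[(1Z)-1-(methoxymethoxy)-4-[(4-methoxybenzyl)oxy]but-1-en-2-yl]-2,2,7a-trimethyl-3a,4-dihydro-1,3-benzodioxol-5(7aH)-one | O=C1C(/C(CCOCc3ccc(OC)cc3)=C\OCOC)=C[C@]2(C)OC(C)(C)O[C@H]2C1
F6 | step 15 | C3 ketone C4 silyl ether from 21 with the 7,8-(E)-alkene intact | C1C(=O)[C@@]2(O[Si](C)(C)C(C)(C)C)COC(C)(C)O[C@H]2[C@@H](OCOC)/C(CCOCc4ccc(OC)cc4)=C/C[C@]3(C)OC(C)(C)O[C@H]31
F7 | step 15 | 7,8-epoxide of F6, oxygen on the face opposite to the C8 oxygen of 37 | C1C(=O)[C@@]2(O[Si](C)(C)C(C)(C)C)COC(C)(C)O[C@H]2[C@@H](OCOC)[C@]5(CCOCc4ccc(OC)cc4)O[C@H]5C[C@]3(C)OC(C)(C)O[C@H]31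
F8 | step 15 | 3,8-diketone with C7–H as in 37 | C1C(=O)[C@@]2(O[Si](C)(C)C(C)(C)C)COC(C)(C)O[C@H]2[C@@H](OCOC)[C@H](CCOCc4ccc(OC)cc4)C(=O)C[C@]3(C)OC(C)(C)O[C@H]31
F9 | step 15 | 8-hydroxy-3-ketone (8R) | C1C(=O)[C@@]2(O[Si](C)(C)C(C)(C)C)COC(C)(C)O[C@H]2[C@@H](OCOC)[C@H](CCOCc4ccc(OC)cc4)[C@H](O)C[C@]3(C)OC(C)(C)O[C@H]31
F10 | step 18 | 1,5,10,15-tetraol from 25 | C1C(=O)[C@@](O[Si](C)(C)C(C)(C)C)(CO)[C@@H](O)[C@@H](OCOC)[C@H](CCOCc4ccc(OC)cc4)[C@H](OC(=O)C(C)=C)C[C@](C)(O)[C@H]1O
F11 | step 18 | 15-O-(tert-butyldiphenylsilyl) 1,5,10-triol | C1C(=O)[C@@](O[Si](C)(C)C(C)(C)C)(CO[Si](c5ccccc5)(c6ccccc6)C(C)(C)C)[C@@H](O)[C@@H](OCOC)[C@H](CCOCc4ccc(OC)cc4)[C@H](OC(=O)C(C)=C)C[C@](C)(O)[C@H]1O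
F12 | step 24 | 12,6-lactol 1,10-diol (both lactol anomers) | C1C(=O)[C@@](O[Si](C)(C)C(C)(C)C)(CO[Si](c5ccccc5)(c6ccccc6)C(C)(C)C)[C@@H](OC(C)=O)[C@H]2OC(O)C(=C)[C@@H]2[C@H](OC(=O)C(C)=C)C[C@](C)(O)[C@H]1O
A1 | alternative 1 | bridged 1-hydroxy-2,3-dihydrofuran with the 4,15-acetonide | C=C(C)C(=O)O[C@@H]1C[C@]2(C)OC(=C[C@H]2O)[C@@]3(COC(C)(C)O3)[C@@H](OC(C)=O)[C@H]2OC(=O)C(=C)[C@@H]21
A2 | alternative 2 | 6-hydroxy-2H-pyran-3(6H)-one with quaternary C4 | C[Si](C)(C)C#C[C@]1(CO[Si](C)(C)C(C)(C)C)O[C@H](O)C=CC1=O
A3 | alternative 3 | C4/C5 diol of the furanone-bridged lactone | CC[Si](CC)(CC)O[C@@H]1C[C@]2(C)OC(=CC2=O)[C@@](O)(COCc4ccc(OC)cc4)[C@@H](O)[C@H]2OC(=O)C[C@@H]21
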